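Numbering: C1 is the ring carbinol carbon carrying C7 (CH2OBz), C2 and C5 are the benzoate carbons, C3=C4 is the alkene and C6 is the free secondary carbinol. With C1→C6 drawn clockwise, 1-OH points up and C7, O2, O5 and O6 point down.
Cuts, in retrosynthetic order: the O–acyl bonds at O5 and O7; the C1/C7 diol and then C1=C7, back to a C1 ketone and a C1 carbinol; the C2–OBz bond, with re-closure of a C1–O–C4 ether bridge; last, the ring bonds C1–C6 and C4–C5.
Enabling feature: in the cyclohexene ring the cis oxygens on C5/C6 lie on the face opposite the oxygen on C1, and C1 and C4 are the ends of the four-carbon unit C1–C2–C3–C4. This is the pattern of an endo-2,3-dioxygenated 7-oxabicyclo[2.2.1]hept-5-ene, that is, furan (C1–C4 plus bridge O) joined to vinylene carbonate (C5, C6 and their oxygens).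
Forward order: one cycloaddition closes the only carbocycle inside the oxabicycle, and the carbonate is then traded for an acetonide. A chiral rhodium catalyst opens the bridge with benzoic acid and leaves 1-OH as the single free hydroxyl. C7 is added there (ketone, methylene, diol), and O7 and O5 are benzoylated last.
Stereochemistry: the endo cycloaddition sets C5/C6 cis and anti to the bridge. The enantiotopos-selective anti SN2′ opening of the meso ether sets the absolute configuration and C2 (trans to O1). Osmylation of the exocyclic alkene on the face away from O2, O6 and the acetonide sets C1.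
Key step: step 1

Assumption: the sense of induction of the chiral ligand (and of Ipc2BH in the first fallback) on meso 5 cannot be read from a direct analogue, so one enantiomer is written and its equally available mirror image is to be used should the opposite series arise.

Step 1
Reactants: 1 furan; 2 vinylene carbonate (1,3-dioxol-2-one)
Product: 3 meso endo-7-oxabicyclo[2.2.1]hept-5-ene-2,3-diyl carbonate (O5 and O6 cis to each other and anti to the C1–O–C4 bridge)
Conditions: 1 (excess, neat), BHT (cat.), sealed steel vessel (autogenous pressure), 120 °C; exo isomer removed by crystallisation/chromatography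
Reagents that add atoms: none
Why: This is a concerted, suprafacial [4+2] Diels–Alder cycloaddition in which the two α-carbons of furan (future C1 and C4) bond to the two alkene carbons of 2 (future C6 and C5); this pair of partners is known to combine thermally to give separable endo and exo adducts, so the closest known reaction type is the reaction itself. The six-membered carbocycle C1–C6 is closed intermolecularly by simultaneous formation of C1–C6 and C4–C5, and the furan oxygen is left as the C1–O–C4 bridge of a 7-oxabicyclo[2.2.1]heptene. The cis relation of O5 and O6 is fixed by the ring-locked Z geometry of 2, the cis relation of the two bridgehead C–O bonds by the furan ring, and the anti relation between bridge and carbonate oxygens by the endo transition state. The step needs endo over exo selectivity: the endo mode, with the carbonate unit under the diene, is the kinetic one, and since the adducts of this sluggish dienophile revert only slowly, the lowest workable temperature and partial conversion should keep kinetic control. The exo isomer and unreacted 1 and 2 are separated and can be recycled. The product is meso, so no absolute configuration has to be set here.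

Step 2
Reactants: 3
Product: 4 meso 7-oxabicyclo[2.2.1]hept-5-ene-2-endo,3-endo-diol
Conditions: K2CO3 (cat.), MeOH, 0 °C to rt
Reagents that add atoms: none
Why: Base-catalysed transesterification (methanolysis) of the five-membered carbonate cleaves only acyl–oxygen bonds, so the endo,cis arrangement at C5/C6 is kept and the oxa bridge and alkene are untouched.

Step 3
Reactants: 4
Product: 5 meso 2-endo,3-endo-O-isopropylidene-7-oxabicyclo[2.2.1]hept-5-ene-2,3-diol (endo acetonide)
Conditions: Me2C(OMe)2, PPTS (cat.), CH2Cl2, rt
Reagents that add atoms: 2,2-dimethoxypropane, COC(C)(C)OC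
Why: Acid-catalysed transketalisation of a cis-1,2-diol gives the cis-fused dioxolane under conditions too mild to open the bridge; the acetonide withdraws less electron density from the bridgeheads than the carbonate, is a poorer β leaving group at the later ketone stage, and can be removed with acid beside benzoates, which a carbonate cannot.

Step 4
Reactants: 5; 6 benzoic acid
Product: 7 2-O-benzoyl-5,6-O-isopropylidene-cyclohex-3-ene-1,2,5,6-tetrol (1-OH up and free, 2-OBz down, O5 and O6 down in the cis-fused acetonide)
Conditions: [Rh(cod)Cl]2 (2.5 mol %), (R)-1-[(S)-2-(diphenylphosphino)ferrocenyl]ethyldi-tert-butylphosphine (5 mol %), Bu4NI (10 mol %), 6, Et3N, tetrahydropyran, 100 °C (sealed)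
Reagents that add atoms: benzoic acid 6, OC(=O)c1ccccc1
Why: Proposed new method: monovalent rhodium carrying the bulky, electron-rich ferrocenyl bisphosphine should bind the exo face of 5 (alkene plus bridge oxygen) and insert into one of the two enantiotopic bridgehead C–O bonds to give a π-allyl rhodium alkoxide spanning C2–C4; after protonation of the alkoxide it should accept benzoate from the face opposite the metal at C2, the allyl end next to the carbinol (attack at C4 is further blocked by O5 on the same face), so that 1-OH and 2-OBz come out trans, the alkene moves to C3=C4 and the ligand fixes the absolute configuration; the closest known reaction type is the rhodium-catalysed asymmetric ring opening of oxabenzonorbornadienes with carboxylates and of 5,6-bis(alkoxymethyl)-7-oxanorbornenes with phenols and amines under iodide-modified forcing conditions, whereas an oxanorbornene with endo C–O substituents next to the ionising bridgehead has not been opened in this way.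

Step 5
Reactants: 7
Product: 8 2-benzoyloxy-5,6-(isopropylidenedioxy)cyclohex-3-en-1-one (2-OBz, O5 and O6 all down)
Conditions: Dess–Martin periodinane, CH2Cl2, 0 °C to rt; filtered and used without chromatography
Reagents that add atoms: none
Why: Dess–Martin oxidation of the only free hydroxyl runs without base, which matters because H-2 of 8 is α to the ketone, allylic and geminal to a benzoate and O5 is a β leaving group, so C2 and C6 should keep their configuration.

Step 6
Reactants: 8
Product: 9 2-benzoyloxy-5,6-(isopropylidenedioxy)-1-methylenecyclohex-3-ene (2-OBz, O5 and O6 down)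
Conditions: Cp2Ti(μ-CH2)(μ-Cl)AlMe2 (Tebbe reagent, 1.1 equiv), pyridine (cat.), THF–toluene, −40 to 0 °C
Reagents that add atoms: Tebbe reagent Cp2Ti(μ-CH2)(μ-Cl)AlMe2, [CH-]1C=CC=C1.[CH-]1C=CC=C1.[Ti+4].[CH2-2].[Cl-].C[Al+]C
Why: In this Tebbe methylenation the non-basic methylidene Cp2Ti=CH2 adds to the ketone through an oxatitanacyclobutane much faster than to benzoate esters at low temperature, so enolisation (epimerisation at C2/C6, β-elimination, aromatisation) and ester methylenation should both be avoided.

Step 7
Reactants: 9
Product: 10 2-benzoyloxy-1-(hydroxymethyl)-5,6-(isopropylidenedioxy)cyclohex-3-en-1-ol (1-OH up, CH2OH down, 2-OBz, O5 and O6 down)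
Conditions: OsO4 (2 mol %), NMO (1.0 equiv), acetone–H2O, 0 °C
Reagents that add atoms: osmium tetroxide, O=[Os](=O)(=O)=O; N-methylmorpholine N-oxide, C[N+]1([O-])CCOCC1; water, O
Why: In this catalytic OsO4/NMO syn-dihydroxylation the oxidant should add to the terminal 1,1-disubstituted alkene from the convex top face, anti to both allylic C–O bonds (O2, O6) and away from the acetonide, which puts 1-OH up and C7 down, while the internal ring cis-alkene is expected to react more slowly when the oxidant is limited to one equivalent at low temperature.

Step 8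
Reactants: 10
Product: 11 [2-benzoyloxy-1-hydroxy-5,6-(isopropylidenedioxy)cyclohex-3-en-1-yl]methyl benzoate (configuration as in 10)
Conditions: BzCl (1.1 equiv), pyridine, CH2Cl2, 0 °C
Reagents that add atoms: benzoyl chloride, O=C(Cl)c1ccccc1
Why: Chemoselective acylation of a primary alcohol beside a tertiary one is standard, and an O2→O7 acyl shift in 10 would be harmless because both positions end up benzoylated.

Step 9
Reactants: 11
Product: 12 [(1R,2R,5S,6S)-2-benzoyloxy-1,5,6-trihydroxycyclohex-3-en-1-yl]methyl benzoate
Conditions: TFA–H2O (4:1), CH2Cl2, 0 °C to rt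
Reagents that add atoms: none
Why: Acid hydrolysis of an isopropylidene acetal breaks only the acetal C–O bonds, so C5 and C6 are retained, and benzoate esters and the electron-poor allylic positions tolerate cold aqueous acid.

Step 10
Reactants: 12
Product: 13 [(1R,2R,5S,6S)-2,5-bis(benzoyloxy)-1,6-dihydroxycyclohex-3-en-1-yl]methyl benzoate (CNP0128482.6)
Conditions: BzCl (1.05 equiv), pyridine, CH2Cl2, −40 to −20 °C
Reagents that add atoms: benzoyl chloride, O=C(Cl)c1ccccc1
Why: This is a kinetic regioselective benzoylation, because in the favoured half-chair (C7 equatorial) 5-OH is pseudo-equatorial, allylic and next to an sp2 carbon, whereas 6-OH is axial and crowded by the quaternary C1 and 1-OH is tertiary, so one equivalent of acyl chloride should react at O5 only and no stereocentre is touched.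

Compound list
1 | furan | c1ccoc1 | starting material
2 | vinylene carbonate | O=C1OC=CO1 | starting material
3 | meso endo-7-oxabicyclo[2.2.1]hept-5-ene-2,3-diyl carbonate | O=C1O[C@@H]2[C@@H]3C=C[C@@H](O3)[C@@H]2O1 | intermediate
4 | meso 7-oxabicyclo[2.2.1]hept-5-ene-2-endo,3-endo-diol | O[C@@H]1[C@@H]2C=C[C@@H](O2)[C@@H]1O | intermediate
5 | meso endo acetonide of 4 | CC1(C)O[C@@H]2[C@@H]3C=C[C@@H](O3)[C@@H]2O1 | intermediate
6 | benzoic acid | OC(=O)c1ccccc1 | starting material
7 | 2-O-benzoyl-5,6-O-isopropylidene-cyclohex-3-ene-1,2,5,6-tetrol (1-OH up; O2, O5, O6 down) | O[C@H]1[C@H](OC(=O)c3ccccc3)C=C[C@@H]2OC(C)(C)O[C@H]12 | intermediate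
8 | 2-benzoyloxy-5,6-(isopropylidenedioxy)cyclohex-3-en-1-one | O=C1[C@H](OC(=O)c3ccccc3)C=C[C@@H]2OC(C)(C)O[C@H]12 | intermediate
9 | 2-benzoyloxy-5,6-(isopropylidenedioxy)-1-methylenecyclohex-3-ene | C=C1[C@H](OC(=O)c3ccccc3)C=C[C@@H]2OC(C)(C)O[C@H]12 | intermediate
10 | C1,C7-diol (1-OH up, CH2OH down) | OC[C@]1(O)[C@H](OC(=O)c3ccccc3)C=C[C@@H]2OC(C)(C)O[C@H]12 | intermediate
11 | C7 benzoate of 10 | O=C(OC[C@]1(O)[C@H](OC(=O)c3ccccc3)C=C[C@@H]2OC(C)(C)O[C@H]12)c4ccccc4 | intermediate
12 | [(1R,2R,5S,6S)-2-benzoyloxy-1,5,6-trihydroxycyclohex-3-en-1-yl]methyl benzoate | O=C(OC[C@]1(O)[C@H](OC(=O)c2ccccc2)C=C[C@H](O)[C@@H]1O)c1ccccc1 | intermediate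
13 | [(1R,2R,5S,6S)-2,5-bis(benzoyloxy)-1,6-dihydroxycyclohex-3-en-1-yl]methyl benzoate | O=C(OC[C@]1(O)[C@H](OC(=O)c2ccccc2)C=C[C@H](OC(=O)c2ccccc2)[C@@H]1O)c1ccccc1 | target

Total step count: 10. Longest linear sequence: 10 steps (from 1 and 2).

Steps most likely to fail

Step 4 (bridge opening).
- What may go wrong: inductive withdrawal by the two endo C–O bonds may slow insertion of rhodium into the bridgehead C–O bond beyond what the catalyst survives. Benzoate delivery from the endo face may be retarded by the acetonide. At 100 °C the benzoate may migrate from O2 to O1. Enantiotopos selection may be weaker than on benzo-fused substrates.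
- Fallback (known chemistry, sets out from 5, returns at 7): the meso alkene is desymmetrised by asymmetric hydroboration and the bridge is then opened by β-elimination.
- (−)-Ipc2BH (from (+)-α-pinene, THF, −25 °C) adds to the exo face of the cis-alkene to give the trialkylborane F1.
- NaBO3·4H2O oxidises F1 with retention to the exo-2-alcohol F2.
- Dess–Martin oxidation gives the 7-oxanorbornan-2-one F3, in which only C3 can enolise.
- TBSOTf/Et3N (CH2Cl2, 0 °C to rt) triggers the established β-elimination of the oxa bridge (C4–O cleavage) and silylates the freed O1, giving the 1-silyloxy enone F4.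
- Luche reduction (NaBH4, CeCl3·7H2O, MeOH, −78 °C) should deliver hydride axially to give the trans allylic alcohol F5 (2-OH down).
- BzCl/pyridine gives the benzoate silyl ether F6, and HF·pyridine (THF, 0 °C) frees 1-OH to give 7.

Step 6 (methylenation).
- What may go wrong: ketone 8 may enolise, followed by β-elimination of O5 and aromatisation. The benzoate carbonyl may be methylenated competitively. The aluminium by-product may erode the acetonide by Lewis acid action.
- Fallback (sets out from 8, returns at 9): a two-stage Peterson olefination.
- Me3SiCH2MgCl precomplexed with anhydrous CeCl3 (THF, −78 °C) is a nucleophilic but barely basic organocerium. It adds to the ketone from the open top face to give the β-hydroxysilane F7.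
- HF·pyridine (THF, 0 °C) eliminates silicon and hydroxyl from F7 to give 9. The C1 configuration of the adduct is lost in the elimination and so does not matter.

Step 7 (dihydroxylation).
- What may go wrong: osmylation of the ring alkene, whose top face is equally open, may compete and lead to mixtures and over-oxidation.
- Fallback (sets out from 9, returns at 11): chemoselectivity is made irrelevant by oxidising both alkenes and restoring the ring alkene afterwards.
- Excess NMO with catalytic OsO4 gives the tetraol F8 (all new oxygens from the top face).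
- BzCl (1 equiv, pyridine, 0 °C) acylates the primary hydroxyl to give the C7 monobenzoate F9.
- 1,1′-Thiocarbonyldiimidazole (toluene, 80 °C) closes the only cis-vicinal secondary diol to give the 3,4-thionocarbonate F10.
- Corey–Winter olefination with 1,3-dimethyl-2-phenyl-1,3,2-diazaphospholidine (40 °C) regenerates C3=C4 stereospecifically and gives 11.

Further compounds
F1 | step 4 | diisopinocampheyl[5-endo,6-endo-(isopropylidenedioxy)-7-oxabicyclo[2.2.1]hept-2-exo-yl]borane | CC1(C)O[C@@H]2[C@@H]3[C@@H](B([C@@H]4C[C@@H]5C[C@H]([C@H]4C)C5(C)C)[C@@H]6C[C@@H]7C[C@H]([C@H]6C)C7(C)C)C[C@@H](O3)[C@@H]2O1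
F2 | step 4 | 5-endo,6-endo-(isopropylidenedioxy)-7-oxabicyclo[2.2.1]heptan-2-exo-ol | CC1(C)O[C@@H]2[C@@H]3[C@@H](O)C[C@@H](O3)[C@@H]2O1
F3 | step 4 | 5-endo,6-endo-(isopropylidenedioxy)-7-oxabicyclo[2.2.1]heptan-2-one | CC1(C)O[C@@H]2[C@@H]3C(=O)C[C@@H](O3)[C@@H]2O1
F4 | step 4 | 1-(tert-butyldimethylsilyloxy)-5,6-(isopropylidenedioxy)cyclohex-3-en-2-one (target numbering; 1-OTBS up, O5 and O6 down) | CC(C)(C)[Si](C)(C)O[C@H]1C(=O)C=C[C@@H]2OC(C)(C)O[C@H]12
F5 | step 4 | 1-O-TBS-5,6-O-isopropylidene-cyclohex-3-ene-1,2,5,6-tetrol (2-OH down) | CC(C)(C)[Si](C)(C)O[C@H]1[C@H](O)C=C[C@@H]2OC(C)(C)O[C@H]12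
F6 | step 4 | 2-O-benzoyl-1-O-TBS-5,6-O-isopropylidene-cyclohex-3-ene-1,2,5,6-tetrol | CC(C)(C)[Si](C)(C)O[C@H]1[C@H](OC(=O)c3ccccc3)C=C[C@@H]2OC(C)(C)O[C@H]12
F7 | step 6 | 2-benzoyloxy-5,6-(isopropylidenedioxy)-1-(trimethylsilylmethyl)cyclohex-3-en-1-ol (CH2SiMe3 up, 1-OH down) | C[Si](C)(C)C[C@@]1(O)[C@H](OC(=O)c3ccccc3)C=C[C@@H]2OC(C)(C)O[C@H]12
F8 | step 7 | 2-benzoyloxy-1-(hydroxymethyl)-5,6-(isopropylidenedioxy)cyclohexane-1,3,4-triol (1-, 3- and 4-OH up) | OC[C@]1(O)[C@H](OC(=O)c3ccccc3)[C@@H](O)[C@@H](O)[C@@H]2OC(C)(C)O[C@H]12
F9 | step 7 | C7 monobenzoate of F8 | O=C(OC[C@]1(O)[C@H](OC(=O)c3ccccc3)[C@@H](O)[C@@H](O)[C@@H]2OC(C)(C)O[C@H]12)c4ccccc4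
F10 | step 7 | 3,4-O-thiocarbonyl derivative of F9 | O=C(OC[C@]1(O)[C@H](OC(=O)c3ccccc3)[C@H]5OC(=S)O[C@H]5[C@@H]2OC(C)(C)O[C@H]12)c4ccccc4
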